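**The balance.** Count one L for each X that reacts: the share of charged X that has reacted stays at or below L charged over X charged. Call this ratio the ceiling; for green, with L as limiting reagent, it is 70.0%, for blue 100%.

| flask | X | L | remark | time |
|---|---|---|---|---|
| south | 0.060 M (fed, over 40 min) | 0.042 M | run made earlier |  |
| north | 0.078 M (fed, over 40 min) | 0.042 M | run made earlier |  |
| blue | 0.042 M (fed, over 40 min) | 0.0420 M |  | 40 min |
| green | 0.060 M | 0.0420 M | everything together at the start | 80 min |

| run | time / min | G / % |
|---|---|---|
| south | 2.50 | 1.2 |
| south | 3.00 | 1.8 |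
| south | 5.00 | 4.5 |
| south | 8.00 | 9.4 |
| south | 12.0 | 17.2 |
| south | 20.0 | 31.1 |
| south | 30.0 | 44.4 |
| north | 2.50 | 2.1 |
| north | 3.00 | 2.2 |
| north | 5.00 | 4.6 |
| north | 8.00 | 10.1 |
| north | 12.0 | 17.5 |
| north | 20.0 | 29.9 |
| north | 30.0 | 40.0 |

(standard deviation of a reading: 0.5 percentage points)

1. the winner by amount of G, in percent of the X charged; "neither" if no more than 2 percentage points parts them (blue / green / neither)
2. how much G is there at the end, in percent of the X charged: blue
3. how much G is there at the end, in percent of the X charged: green

- percentages count the whole charge, also what has not yet gone in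
- a reading or a percentage of G counts all its forms, free or not

**The curve.** Draw the south run against its feed. From 8.00 min to 20.0 min the feed adds 30.0% of the charge and G gains 22 percentage points. Mark the knee next: over the following 25.0% of feed, G gains 13 points. South and north still coincide at 12.0 min, at 17.2% and 17.5%. At 30.0 min north lies lower, 40.0% against 44.4%, and its ceiling is also lower, 53.8% against 70.0%.

**My estimate.** Put blue on the south curve and repeat its last gain: my estimate for blue is about 57.7% at 40 min. For green, a batch flask unlike these runs, I commit to nothing beyond its ceiling.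

**The forecast.** It names blue as winner, with blue at 76% (68% to 84%), above my figure, and green at 65% (60% to 69%), saying “a little is lost or left unused”. Its green figure is the view of L turned wholly into G.

**The result.** Blue gives 61.7% and green 36.5%, so blue wins.

    L → D (k = 9.70 × 10⁻⁵ s⁻¹)
    G ⇌ J (K = 1.10, k = 2.70 × 10⁻⁴ s⁻¹)
    L + G ⇌ Z, settled at all times (K = 56.0 L mol⁻¹)
    X + L → G, rate k4*[X]*[L]^0.5 (k = 0.0180 L⁰·⁵ mol⁻⁰·⁵ s⁻¹)

Green holds 32.5% as J at 80.0 min. Its reacted share, 69.0%, stands against the ceiling of 70.0%, and that share is held as G and J together.

**A second flask.** Charge green with 0.011 M of L instead: the ceiling becomes 18.3%. That flask ends with 81.8% of X left, so 18.2% has reacted, split into 9.52% G and 8.70% J.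

The runs were computed from invented constants, noise included.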